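**Retrosynthetic overview**
1. The route rests on the ring-cis trisubstituted C1=C10 alkene of the ten-membered carbocycle C1–C10 (C10 bears C14). It is the last skeletal bond made, by extruding SO2 from an eleven-membered cyclic sulfone in which sulfur bridges C1 and C10 (Ramberg–Bäcklund ring contraction).
2. The thiacycle is closed through the S–C1 bond (C10 thiolate on a primary C1 chloride) in an open C1–C10 chain that already holds C6, C7 and C8.
3. The chain comes from an Evans syn-aldol (C6–C7 bond, sets C6 and C7) between the (E)-enal C1–C6/C15 and an N-acyl oxazolidinone C11/C7–C10/C14 whose C8 centre is bought with dioxane 9. The acyl carbon C11 then becomes the 2-propenyl unit (C12 from PMBOCH2Li, C13 from Cp2TiMe2).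
4. Ring order: eleven-membered thiacycle (step 18), ten-membered carbocycle (step 20), γ-lactone (step 25). Protecting groups are chosen for the end game: O8 TES comes off first for the ester, O12 and O14 PMB fall together to feed one oxidation, O6 TBS next, O15 TBDPS last.

Key step: step 20

Remark: germacrane numbering is used throughout (ring C1–C10, lactone carbons C11–C13, C14 on C10, C15 on C4); C6, C7 and C8 keep the spatial arrangement of the target (6R,7S,8R there) in every intermediate even where the CIP letters would change, C10 is carried as one epimer although either would serve, "ring-cis" means that the two ring carbons flanking the double bond lie on the same side, and TBS = tert-butyldimethylsilyl, TES = triethylsilyl, TBDPS = tert-butyldiphenylsilyl, PMB = 4-methoxybenzyl.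

**Route**

Step 1
Reactants: 1 but-2-yne-1,4-diol
Product: 2 4-[(tert-butyldiphenylsilyl)oxy]but-2-yn-1-ol
Conditions: NaH (1.0 equiv), THF, 0 °C; TBDPSCl (1.0 equiv); 1 in threefold excess
Reagents that add atoms: tert-butyl(chloro)diphenylsilane, CC(C)(C)[Si](Cl)(c1ccccc1)c1ccccc1
Why: O-silylation of the monoalkoxide of a symmetric diol used in excess should give mainly the monoether.

Step 2
Reactants: 2 4-[(tert-butyldiphenylsilyl)oxy]but-2-yn-1-ol
Product: 4 (Z)-4-[(tert-butyldiphenylsilyl)oxy]-3-iodobut-2-en-1-ol, via cyclic vinylalanate 3 (not isolated)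
Conditions: NaAlH2(OCH2CH2OMe)2, THF, 0 °C; then I2, THF, −78 °C
Reagents that add atoms: iodine, [I][I]
Why: Hydroxyl-directed trans-hydroalumination of the propargylic alcohol places aluminium on the distal alkyne carbon in a five-membered chelate, and iodinolysis with retention should give the Z-vinyl iodide with iodine cis to CH2OH.

Step 3
Reactants: 4 (Z)-4-[(tert-butyldiphenylsilyl)oxy]-3-iodobut-2-en-1-ol; 5 allyloxy(tert-butyl)dimethylsilane
Product: 7 (E)-6-[(tert-butyldimethylsilyl)oxy]-3-{[(tert-butyldiphenylsilyl)oxy]methyl}hex-2-en-1-ol, via alkylborane 6 (not isolated)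
Conditions: 5, 9-BBN, THF, 0 °C → rt; then 4, PdCl2(dppf) (cat.), AsPh3, Cs2CO3, DMF/H2O, rt
Reagents that add atoms: none
Why: Anti-Markovnikov hydroboration of the allyl ether followed by B-alkyl Suzuki–Miyaura coupling with retention at the vinyl iodide attaches C1–C3 cis to C6 and so fixes the ring-cis C4=C5 geometry.

Step 4
Reactants: 7 (E)-6-[(tert-butyldimethylsilyl)oxy]-3-{[(tert-butyldiphenylsilyl)oxy]methyl}hex-2-en-1-ol
Product: 8 (E)-6-[(tert-butyldimethylsilyl)oxy]-3-{[(tert-butyldiphenylsilyl)oxy]methyl}hex-2-enal (CHO = C6)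
Conditions: MnO2, CH2Cl2, rt
Reagents that add atoms: none
Why: Allylic oxidation with MnO2 converts the primary allylic alcohol into the enal without touching the silyl ethers or the alkene geometry.

Step 5
Reactants: 9 tert-butyl 2-[(4R,6S)-6-(hydroxymethyl)-2,2-dimethyl-1,3-dioxan-4-yl]acetate
Product: 10 tert-butyl 2-[(4R,6S)-6-{[(4-methoxybenzyl)oxy]methyl}-2,2-dimethyl-1,3-dioxan-4-yl]acetate
Conditions: NaH, PMBCl, Bu4NI (cat.), THF/DMF, 0 °C → rt
Reagents that add atoms: 4-methoxybenzyl chloride, COc1ccc(CCl)cc1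
Why: Williamson etherification of the primary alkoxide protects O14, and the acetonide and the tert-butyl ester should tolerate NaH at this temperature.

Step 6
Reactants: 10 tert-butyl 2-[(4R,6S)-6-{[(4-methoxybenzyl)oxy]methyl}-2,2-dimethyl-1,3-dioxan-4-yl]acetate
Product: 11 2-[(4R,6S)-6-{[(4-methoxybenzyl)oxy]methyl}-2,2-dimethyl-1,3-dioxan-4-yl]acetic acid
Conditions: KOH, MeOH/H2O (3:1), 60 °C; then aq. KHSO4 to pH 4, 0 °C
Reagents that add atoms: potassium hydroxide, [K+].[OH-]
Why: Saponification of the unhindered acetic ester by warm hydroxide (acyl–oxygen cleavage) leaves the base-stable acetonide and PMB ether intact, and acidification only to pH 4 spares the acetonide.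

Step 7
Reactants: 11 2-[(4R,6S)-6-{[(4-methoxybenzyl)oxy]methyl}-2,2-dimethyl-1,3-dioxan-4-yl]acetic acid
Product: 13 (S)-4-benzyl-3-{2-[(4R,6S)-6-{[(4-methoxybenzyl)oxy]methyl}-2,2-dimethyl-1,3-dioxan-4-yl]acetyl}oxazolidin-2-one, via mixed pivalic anhydride 12 (not isolated)
Conditions: PivCl, Et3N, THF, −20 °C; then (S)-4-benzyloxazolidin-2-one, LiCl, rt
Reagents that add atoms: (S)-4-benzyloxazolidin-2-one, O=C1N[C@@H](Cc2ccccc2)CO1
Why: N-Acylation of the oxazolidinone through the mixed pivalic anhydride with LiCl activation gives the imide (C11 carbonyl, C7 methylene) without touching the C8 centre.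

Step 8
Reactants: 13 (S)-4-benzyl-3-{2-[(4R,6S)-6-{[(4-methoxybenzyl)oxy]methyl}-2,2-dimethyl-1,3-dioxan-4-yl]acetyl}oxazolidin-2-one; 8 (E)-6-[(tert-butyldimethylsilyl)oxy]-3-{[(tert-butyldiphenylsilyl)oxy]methyl}hex-2-enal
Product: 16 syn-aldol imide (C11 N-acyl oxazolidinone; 6-OH; 8,10-O-isopropylidene; 1-OTBS; 14-OPMB; 15-OTBDPS), via boron enolate 14 (not isolated), via boron aldolate 15 (not isolated)
Conditions: 13, Bu2BOTf, i-Pr2NEt, CH2Cl2, −78 → 0 °C; 8, −78 → 0 °C; pH 7 buffer, MeOH, H2O2, 0 °C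
Reagents that add atoms: none
Why: In this Evans syn-aldol the Z-boron enolate reacts through a chair Zimmerman–Traxler transition state on the face away from the benzyl group of the (S)-auxiliary, which should set C7 and C6 syn in the absolute sense of the target next to the existing C8 centre.

Step 9
Reactants: 16 syn-aldol imide
Product: 17 Weinreb amide (C11 N-methoxy-N-methylamide; 6-OH; 8,10-O-isopropylidene; 1-OTBS; 14-OPMB; 15-OTBDPS)
Conditions: AlMe3, MeNHOMe·HCl, THF, −20 → 0 °C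
Reagents that add atoms: N,O-dimethylhydroxylamine hydrochloride, CNOC.Cl
Why: Aluminium amide transamination of the imide (Weinreb amide formation) is assisted by the free C6 hydroxyl as an aluminium chelate and should release the auxiliary without epimerising C7.

Step 10
Reactants: 17 Weinreb amide
Product: 18 6-O-TBS Weinreb amide
Conditions: TBSOTf, 2,6-lutidine, CH2Cl2, −78 → 0 °C
Reagents that add atoms: tert-butyldimethylsilyl triflate, CC(C)(C)[Si](C)(C)OS(=O)(=O)C(F)(F)F
Why: O-Silylation with the silyl triflate and a hindered base protects the hindered allylic C6 hydroxyl under conditions that the acetonide and the other ethers survive.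

Step 11
Reactants: 19 4-methoxybenzyl alcohol; 20 tributyl(iodomethyl)stannane
Product: 21 tributyl{[(4-methoxybenzyl)oxy]methyl}stannane
Conditions: 19, NaH, THF/DMF, 0 °C; then 20, rt
Reagents that add atoms: none
Why: Williamson etherification of the benzylic alkoxide with the iodomethylstannane gives the α-alkoxystannane that serves as the C12 carbanion source.

Step 12
Reactants: 18 6-O-TBS Weinreb amide; 21 tributyl{[(4-methoxybenzyl)oxy]methyl}stannane
Product: 24 C11 ketone bearing C12H2OPMB (6-OTBS; 8,10-O-isopropylidene; 1-OTBS; 14-OPMB; 15-OTBDPS), via alkoxymethyllithium 22 (not isolated), via tetrahedral lithium adduct 23 (not isolated)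
Conditions: 21, n-BuLi, THF, −78 °C; then 18, −78 → −40 °C; aq. NH4Cl
Reagents that add atoms: none
Why: Tin–lithium exchange gives the α-alkoxymethyllithium, which adds once to the Weinreb amide because the chelated tetrahedral adduct persists until work-up (Weinreb ketone synthesis), so C12 is joined to C11.

Step 13
Reactants: 24 C11 ketone
Product: 25 11(13)-alkene (2-propenyl unit C11(=C13H2)C12H2OPMB on C7; 6-OTBS; 8,10-O-isopropylidene; 1-OTBS; 14-OPMB; 15-OTBDPS)
Conditions: Cp2TiMe2, toluene, 65 °C, dark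
Reagents that add atoms: dimethyltitanocene Cp2TiMe2, [CH3-].[CH3-].[Ti+4].c1cc[cH-]c1.c1cc[cH-]c1
Why: Petasis methylenation with the non-basic titanium methylidene converts the hindered, enolisable ketone into the 1,1-disubstituted alkene without epimerising C7 or eliminating the C6 silyloxy group.

Step 14
Reactants: 25 11(13)-alkene
Product: 26 1,8,10-triol (6-OTBS; 12-OPMB; 14-OPMB; 15-OTBDPS)
Conditions: CSA (0.1 equiv), MeOH/CH2Cl2, 0 °C → rt
Reagents that add atoms: none
Why: Acid-catalysed transketalisation of the acetonide and methanolysis of the primary TBS ether proceed under conditions that the hindered secondary TBS ether, the TBDPS ether and the PMB ethers should survive.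

Step 15
Reactants: 26 1,8,10-triol
Product: 28 1-chloro-8,10-diol, via alkoxyphosphonium chloride 27 (not isolated)
Conditions: PPh3 (1.2 equiv), CCl4, CH2Cl2, 0 °C → rt
Reagents that add atoms: carbon tetrachloride, ClC(Cl)(Cl)Cl
Why: The Appel reaction is selective for the primary C1 hydroxyl over the two secondary ones and gives a primary chloride that is inert to thioacetate in the next step yet displaceable by an intramolecular thiolate.

Step 16
Reactants: 28 1-chloro-8,10-diol
Product: 30 (10R)-10-S-acetyl thioester of the 1-chloro-8-ol, via alkoxyphosphonium thioacetate 29 (not isolated)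
Conditions: PPh3, DIAD, THF, 0 °C; then 28, AcSH, 0 °C → rt
Reagents that add atoms: thioacetic acid, CC(=O)S
Why: Mitsunobu thioacylation with inversion should occur at the C10 carbinol, which is flanked by two CH2 groups, far faster than at the C8 carbinol shielded by the fully substituted C7.

Step 17
Reactants: 30 (10R)-10-S-acetyl thioester of the 1-chloro-8-ol
Product: 31 8-O-TES ether of 30
Conditions: TESOTf, 2,6-lutidine, CH2Cl2, −78 °C
Reagents that add atoms: triethylsilyl triflate, CC[Si](CC)(CC)OS(=O)(=O)C(F)(F)F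
Why: O-Silylation of the remaining hindered C8 hydroxyl with the silyl triflate leaves the thioester and the alkyl chloride untouched and gives the one silyl ether that can later be removed before all others.

Step 18
Reactants: 31 8-O-TES ether of 30
Product: 33 eleven-membered cyclic sulfide (S bridging C1 and C10; 10R; 6-OTBS; 8-OTES; 12-OPMB; 14-OPMB; 15-OTBDPS), via potassium thiolate 32 (not isolated)
Conditions: K2CO3, degassed MeOH/DMF (1:4), slow addition of 31 to 0.001 M, rt → 40 °C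
Reagents that add atoms: none
Why: Methanolysis of the thioacetate frees the C10 thiolate, which displaces the primary C1 chloride (SN2 macrocyclic thioetherification) under high dilution, helped by the cis C4=C5 bond that turns the chain ends toward each other.

Step 19
Reactants: 33 eleven-membered cyclic sulfide
Product: 34 eleven-membered cyclic sulfone (SO2 bridging C1 and C10; 10R; 6-OTBS; 8-OTES; 12-OPMB; 14-OPMB; 15-OTBDPS)
Conditions: (NH4)6Mo7O24·4H2O (cat.), 30% H2O2, EtOH/THF, 0 °C → rt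
Reagents that add atoms: hydrogen peroxide, OO
Why: Molybdate-catalysed peroxide oxidation takes the sulfide to the sulfone (S-oxidation) much faster than it epoxidises the alkenes.

Step 20
Reactants: 34 eleven-membered cyclic sulfone
Product: 37 ten-membered triene (ring-cis C1=C10 and C4=C5; 6-OTBS; 8-OTES; 12-OPMB; 14-OPMB; 15-OTBDPS), via α-bromo sulfone 35 (not isolated), via episulfone 36 (not isolated)
Conditions: KOH/Al2O3, CBr2F2, t-BuOH/CH2Cl2, 0 °C → rt
Reagents that add atoms: none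
Why: Solid KOH removes a proton at C1 (the less hindered α-carbon), the carbanion is brominated by CBr2F2 to give 35, and deprotonation at C10 then lets the α'-carbanion displace bromide from C1 in a 3-exo-tet closure to the episulfone 36, which loses SO2 in a stereospecific cheletropic step to leave the C1=C10 double bond (bromination at C10 followed by closure from C1 would give the same episulfone). The closest known reaction type is the Ramberg–Bäcklund reaction with in situ halogenation, as used to contract medium-ring sulfones to cycloalkenes. The ten-membered carbocycle is thus not closed by an end-to-end cyclisation: the only ring-forming event is the three-membered 3-exo-tet closure inside the eleven-membered ring, and the carbocycle results from excision of the sulfur atom. No stereocentre is created, the C10 centre disappears, and C6, C7 and C8 carry no acidic hydrogen under these conditions. The selectivity needed is the ring-cis geometry (C14 trans to C2), which should follow because carbanion formation is reversible under hydroxide and only the cis-fused episulfone (C2 and C9 on the same face) fits a ten-membered ring that already holds the cis C4=C5 bond. Loss of the C14 alkoxide from the C10 carbanion is the competing path and is held back because an alkoxide is a far poorer leaving group than the bromide that the same carbanion reaches intramolecularly, while silyl ethers, PMB ethers and the other alkenes are inert to KOH/Al2O3 and CBr2F2 at 0 °C.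

Step 21
Reactants: 37 ten-membered triene
Product: 38 8-ol (6-OTBS; 12-OPMB; 14-OPMB; 15-OTBDPS)
Conditions: PPTS, MeOH/CH2Cl2, rt
Reagents that add atoms: none
Why: Mild acid methanolysis cleaves the triethylsilyl ether selectively, since the TBS and TBDPS ethers and both PMB ethers are far more stable (selective desilylation).

Step 22
Reactants: 38 8-ol
Product: 39 8-O-(3-methylbutanoyl) ester (6-OTBS; 12-OPMB; 14-OPMB; 15-OTBDPS)
Conditions: (i-PrCH2CO)2O, Et3N, DMAP, CH2Cl2, rt
Reagents that add atoms: 3-methylbutanoic anhydride, CC(C)CC(=O)OC(=O)CC(C)C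
Why: DMAP-catalysed acyl transfer to the only free hydroxyl installs the C8 isovalerate.

Step 23
Reactants: 39 8-O-(3-methylbutanoyl) ester
Product: 40 12,14-diol (6-OTBS; 8-O-isovalerate; 15-OTBDPS)
Conditions: DDQ, CH2Cl2/pH 7 buffer, 0 °C
Reagents that add atoms: none
Why: Oxidative cleavage of both PMB ethers by DDQ (hydride abstraction to the oxocarbenium ion and hydrolysis) frees the C12 and C14 allylic alcohols while silyl ethers and the ester are inert.

Step 24
Reactants: 40 12,14-diol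
Product: 41 6,12,14-triol (8-O-isovalerate; 15-OTBDPS)
Conditions: HF·pyridine, pyridine, THF, 0 °C → rt
Reagents that add atoms: none
Why: Buffered HF·pyridine should remove the secondary allylic TBS ether at C6 faster than the primary TBDPS ether at C15, which is much more stable to acid-assisted fluoride cleavage (selective desilylation).

Step 25
Reactants: 41 6,12,14-triol
Product: 44 15-O-TBDPS ether of the target (6,12-olide; C14 aldehyde; 8-O-isovalerate), via hydroxy dialdehyde 42 (not isolated), via lactol 43 (not isolated)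
Conditions: TEMPO (0.2 equiv), PhI(OAc)2 (3.5 equiv), CH2Cl2, rt
Reagents that add atoms: none
Why: TEMPO/PhI(OAc)2 oxidises the two primary allylic alcohols in preference to the secondary one, the C12 aldehyde is trapped by the C6 hydroxyl as the cis-fused lactol and oxidised on to the α-methylene γ-lactone (oxidative lactonisation), and the C14 alcohol gives the enal in the same operation.

Step 26
Reactants: 44 15-O-TBDPS ether of the target
Product: 45 (1(10)E,4E,6R,7S,8R)-15-hydroxy-8-(3-methylbutanoyloxy)-14-oxogermacra-1(10),4,11(13)-trien-12,6-olide (CNP0345200.7)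
Conditions: HF·pyridine, THF, 0 °C → rt
Reagents that add atoms: none
Why: Fluoride cleavage of the primary TBDPS ether under mildly acidic conditions frees the C15 alcohol and should leave the α-methylene lactone, the enal and the ester intact (desilylation).

**Compound list**
1 | but-2-yne-1,4-diol | OCC#CCO | starting material
2 | 4-[(tert-butyldiphenylsilyl)oxy]but-2-yn-1-ol | OCC#CCO[Si](c1ccccc1)(c1ccccc1)C(C)(C)C | intermediate
3 | cyclic vinylalanate, sodium salt (Al on the carbon bearing CH2OTBDPS, chelated by the alkoxide; not isolated) | [Na+].COCCO[Al-]1(OCCOC)OCC=C1CO[Si](c1ccccc1)(c1ccccc1)C(C)(C)C | intermediate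
4 | (Z)-4-[(tert-butyldiphenylsilyl)oxy]-3-iodobut-2-en-1-ol | OC/C=C(\I)CO[Si](c1ccccc1)(c1ccccc1)C(C)(C)C | intermediate
5 | allyloxy(tert-butyl)dimethylsilane | C=CCO[Si](C)(C)C(C)(C)C | starting material
6 | 9-[3-(tert-butyldimethylsilyloxy)propyl]-9-borabicyclo[3.3.1]nonane (not isolated) | CC(C)(C)[Si](C)(C)OCCCB1C2CCCC1CCC2 | intermediate
7 | (E)-6-[(tert-butyldimethylsilyl)oxy]-3-{[(tert-butyldiphenylsilyl)oxy]methyl}hex-2-en-1-ol | OC/C=C(\CCCO[Si](C)(C)C(C)(C)C)CO[Si](c1ccccc1)(c1ccccc1)C(C)(C)C | intermediate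
8 | (E)-6-[(tert-butyldimethylsilyl)oxy]-3-{[(tert-butyldiphenylsilyl)oxy]methyl}hex-2-enal | O=C/C=C(\CCCO[Si](C)(C)C(C)(C)C)CO[Si](c1ccccc1)(c1ccccc1)C(C)(C)C | intermediate
9 | tert-butyl 2-[(4R,6S)-6-(hydroxymethyl)-2,2-dimethyl-1,3-dioxan-4-yl]acetate | CC(C)(C)OC(=O)C[C@H]1C[C@@H](CO)OC(C)(C)O1 | starting material
10 | tert-butyl 2-[(4R,6S)-6-{[(4-methoxybenzyl)oxy]methyl}-2,2-dimethyl-1,3-dioxan-4-yl]acetate | CC(C)(C)OC(=O)C[C@H]1C[C@@H](COCc2ccc(OC)cc2)OC(C)(C)O1 | intermediate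
11 | 2-[(4R,6S)-6-{[(4-methoxybenzyl)oxy]methyl}-2,2-dimethyl-1,3-dioxan-4-yl]acetic acid | OC(=O)C[C@H]1C[C@@H](COCc2ccc(OC)cc2)OC(C)(C)O1 | intermediate
12 | mixed pivalic anhydride of 11 (not isolated) | CC(C)(C)C(=O)OC(=O)C[C@H]1C[C@@H](COCc2ccc(OC)cc2)OC(C)(C)O1 | intermediate
13 | (S)-4-benzyl-3-{2-[(4R,6S)-6-{[(4-methoxybenzyl)oxy]methyl}-2,2-dimethyl-1,3-dioxan-4-yl]acetyl}oxazolidin-2-one | O=C(C[C@H]1C[C@@H](COCc2ccc(OC)cc2)OC(C)(C)O1)N1C(=O)OC[C@@H]1Cc1ccccc1 | intermediate
14 | (Z)-dibutylboron enolate of 13 (not isolated) | CCCCB(CCCC)O/C(=C\[C@H]1C[C@@H](COCc2ccc(OC)cc2)OC(C)(C)O1)N1C(=O)OC[C@@H]1Cc1ccccc1 | intermediate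
15 | dibutylboron aldolate of 16 (not isolated) | O=C([C@@H]([C@H]1C[C@@H](COCc2ccc(OC)cc2)OC(C)(C)O1)[C@H](OB(CCCC)CCCC)/C=C(\CCCO[Si](C)(C)C(C)(C)C)CO[Si](c1ccccc1)(c1ccccc1)C(C)(C)C)N1C(=O)OC[C@@H]1Cc1ccccc1 | intermediate
16 | syn-aldol imide: open C1–C10 chain, C11 N-acyl (S)-4-benzyloxazolidinone, 6-OH, 8,10-O-isopropylidene, 1-OTBS, 14-OPMB, 15-OTBDPS, 4E | O=C([C@@H]([C@H]1C[C@@H](COCc2ccc(OC)cc2)OC(C)(C)O1)[C@H](O)/C=C(\CCCO[Si](C)(C)C(C)(C)C)CO[Si](c1ccccc1)(c1ccccc1)C(C)(C)C)N1C(=O)OC[C@@H]1Cc1ccccc1 | intermediate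
17 | Weinreb amide: as 16 with C11 N-methoxy-N-methylamide | CON(C)C(=O)[C@@H]([C@H]1C[C@@H](COCc2ccc(OC)cc2)OC(C)(C)O1)[C@H](O)/C=C(\CCCO[Si](C)(C)C(C)(C)C)CO[Si](c1ccccc1)(c1ccccc1)C(C)(C)C | intermediate
18 | 6-O-TBS Weinreb amide | CON(C)C(=O)[C@@H]([C@H]1C[C@@H](COCc2ccc(OC)cc2)OC(C)(C)O1)[C@H](O[Si](C)(C)C(C)(C)C)/C=C(\CCCO[Si](C)(C)C(C)(C)C)CO[Si](c1ccccc1)(c1ccccc1)C(C)(C)C | intermediate
19 | 4-methoxybenzyl alcohol | COc1ccc(CO)cc1 | starting material
20 | tributyl(iodomethyl)stannane | CCCC[Sn](CCCC)(CCCC)CI | starting material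
21 | tributyl{[(4-methoxybenzyl)oxy]methyl}stannane | CCCC[Sn](CCCC)(CCCC)COCc1ccc(OC)cc1 | intermediate
22 | [(4-methoxybenzyl)oxy]methyllithium (not isolated) | [Li]COCc1ccc(OC)cc1 | intermediate
23 | tetrahedral lithium adduct at C11 (not isolated; C11 unassigned) | CON(C)C(O[Li])(COCc1ccc(OC)cc1)[C@@H]([C@H]1C[C@@H](COCc2ccc(OC)cc2)OC(C)(C)O1)[C@H](O[Si](C)(C)C(C)(C)C)/C=C(\CCCO[Si](C)(C)C(C)(C)C)CO[Si](c1ccccc1)(c1ccccc1)C(C)(C)C | intermediate
24 | C11 ketone bearing C12H2OPMB; 6-OTBS, 8,10-O-isopropylidene, 1-OTBS, 14-OPMB, 15-OTBDPS | O=C(COCc1ccc(OC)cc1)[C@@H]([C@H]1C[C@@H](COCc2ccc(OC)cc2)OC(C)(C)O1)[C@H](O[Si](C)(C)C(C)(C)C)/C=C(\CCCO[Si](C)(C)C(C)(C)C)CO[Si](c1ccccc1)(c1ccccc1)C(C)(C)C | intermediate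
25 | 11(13)-alkene: 2-propenyl unit C11(=C13H2)C12H2OPMB on C7, otherwise as 24 | C=C(COCc1ccc(OC)cc1)[C@@H]([C@H]1C[C@@H](COCc2ccc(OC)cc2)OC(C)(C)O1)[C@H](O[Si](C)(C)C(C)(C)C)/C=C(\CCCO[Si](C)(C)C(C)(C)C)CO[Si](c1ccccc1)(c1ccccc1)C(C)(C)C | intermediate
26 | 1,8,10-triol (10S); 6-OTBS, 12-OPMB, 14-OPMB, 15-OTBDPS | C=C(COCc1ccc(OC)cc1)[C@@H]([C@H](O)C[C@H](O)COCc1ccc(OC)cc1)[C@H](O[Si](C)(C)C(C)(C)C)/C=C(\CCCO)CO[Si](c1ccccc1)(c1ccccc1)C(C)(C)C | intermediate
27 | C1 alkoxytriphenylphosphonium chloride of 26 (not isolated) | C=C(COCc1ccc(OC)cc1)[C@@H]([C@H](O)C[C@H](O)COCc1ccc(OC)cc1)[C@H](O[Si](C)(C)C(C)(C)C)/C=C(\CCCO[P+](c1ccccc1)(c1ccccc1)c1ccccc1)CO[Si](c1ccccc1)(c1ccccc1)C(C)(C)C.[Cl-] | intermediate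
28 | 1-chloro-8,10-diol (10S) | C=C(COCc1ccc(OC)cc1)[C@@H]([C@H](O)C[C@H](O)COCc1ccc(OC)cc1)[C@H](O[Si](C)(C)C(C)(C)C)/C=C(\CCCCl)CO[Si](c1ccccc1)(c1ccccc1)C(C)(C)C | intermediate
29 | C10 alkoxytriphenylphosphonium thioacetate of 28 (not isolated) | C=C(COCc1ccc(OC)cc1)[C@@H]([C@H](O)C[C@H](O[P+](c1ccccc1)(c1ccccc1)c1ccccc1)COCc1ccc(OC)cc1)[C@H](O[Si](C)(C)C(C)(C)C)/C=C(\CCCCl)CO[Si](c1ccccc1)(c1ccccc1)C(C)(C)C.CC(=O)[S-] | intermediate
30 | (10R)-10-S-acetyl thioester of the 1-chloro-8-ol | C=C(COCc1ccc(OC)cc1)[C@@H]([C@H](O)C[C@@H](SC(C)=O)COCc1ccc(OC)cc1)[C@H](O[Si](C)(C)C(C)(C)C)/C=C(\CCCCl)CO[Si](c1ccccc1)(c1ccccc1)C(C)(C)C | intermediate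
31 | 8-O-TES ether of 30 | C=C(COCc1ccc(OC)cc1)[C@@H]([C@H](O[Si](CC)(CC)CC)C[C@@H](SC(C)=O)COCc1ccc(OC)cc1)[C@H](O[Si](C)(C)C(C)(C)C)/C=C(\CCCCl)CO[Si](c1ccccc1)(c1ccccc1)C(C)(C)C | intermediate
32 | potassium C10 thiolate of 31 (not isolated) | C=C(COCc1ccc(OC)cc1)[C@@H]([C@H](O[Si](CC)(CC)CC)C[C@@H]([S-])COCc1ccc(OC)cc1)[C@H](O[Si](C)(C)C(C)(C)C)/C=C(\CCCCl)CO[Si](c1ccccc1)(c1ccccc1)C(C)(C)C.[K+] | intermediate
33 | eleven-membered cyclic sulfide, S bridging C1 and C10 (10R); 6-OTBS, 8-OTES, 12-OPMB, 14-OPMB, 15-OTBDPS | COc1ccc(COC[C@@H]2SCCC/C(CO[Si](c3ccccc3)(c3ccccc3)C(C)(C)C)=C\[C@@H](O[Si](C)(C)C(C)(C)C)[C@@H](C(=C)COCc3ccc(OC)cc3)[C@H](O[Si](CC)(CC)CC)C2)cc1 | intermediate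
34 | eleven-membered cyclic sulfone (10R), precursor of the key step | COc1ccc(COC[C@@H]2S(=O)(=O)CCC/C(CO[Si](c3ccccc3)(c3ccccc3)C(C)(C)C)=C\[C@@H](O[Si](C)(C)C(C)(C)C)[C@@H](C(=C)COCc3ccc(OC)cc3)[C@H](O[Si](CC)(CC)CC)C2)cc1 | intermediate
35 | α-bromo sulfone, bromine on C1 (not isolated; C1 unassigned) | COc1ccc(COC[C@@H]2S(=O)(=O)C(Br)CC/C(CO[Si](c3ccccc3)(c3ccccc3)C(C)(C)C)=C\[C@@H](O[Si](C)(C)C(C)(C)C)[C@@H](C(=C)COCc3ccc(OC)cc3)[C@H](O[Si](CC)(CC)CC)C2)cc1 | intermediate
36 | episulfone (thiirane 1,1-dioxide across C1–C10, C2 and C9 cis; not isolated; C1 and C10 unassigned) | COc1ccc(COCC23S(=O)(=O)C2CC/C(CO[Si](c2ccccc2)(c2ccccc2)C(C)(C)C)=C\[C@@H](O[Si](C)(C)C(C)(C)C)[C@@H](C(=C)COCc2ccc(OC)cc2)[C@H](O[Si](CC)(CC)CC)C3)cc1 | intermediate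
37 | ten-membered triene, ring-cis C1=C10 and C4=C5; 6-OTBS, 8-OTES, 12-OPMB, 14-OPMB, 15-OTBDPS | COc1ccc(COC/C2=C/CC/C(CO[Si](c3ccccc3)(c3ccccc3)C(C)(C)C)=C\[C@@H](O[Si](C)(C)C(C)(C)C)[C@@H](C(=C)COCc3ccc(OC)cc3)[C@H](O[Si](CC)(CC)CC)C2)cc1 | intermediate
38 | 8-ol of 37 | COc1ccc(COC/C2=C/CC/C(CO[Si](c3ccccc3)(c3ccccc3)C(C)(C)C)=C\[C@@H](O[Si](C)(C)C(C)(C)C)[C@@H](C(=C)COCc3ccc(OC)cc3)[C@H](O)C2)cc1 | intermediate
39 | 8-O-(3-methylbutanoyl) ester of 38 | COc1ccc(COC/C2=C/CC/C(CO[Si](c3ccccc3)(c3ccccc3)C(C)(C)C)=C\[C@@H](O[Si](C)(C)C(C)(C)C)[C@@H](C(=C)COCc3ccc(OC)cc3)[C@H](OC(=O)CC(C)C)C2)cc1 | intermediate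
40 | 12,14-diol; 6-OTBS, 8-O-isovalerate, 15-OTBDPS | OC/C1=C/CC/C(CO[Si](c2ccccc2)(c2ccccc2)C(C)(C)C)=C\[C@@H](O[Si](C)(C)C(C)(C)C)[C@@H](C(=C)CO)[C@H](OC(=O)CC(C)C)C1 | intermediate
41 | 6,12,14-triol; 8-O-isovalerate, 15-OTBDPS | OC/C1=C/CC/C(CO[Si](c2ccccc2)(c2ccccc2)C(C)(C)C)=C\[C@@H](O)[C@@H](C(=C)CO)[C@H](OC(=O)CC(C)C)C1 | intermediate
42 | hydroxy dialdehyde: 6-OH, C12 and C14 aldehydes (not isolated) | O=C/C1=C/CC/C(CO[Si](c2ccccc2)(c2ccccc2)C(C)(C)C)=C\[C@@H](O)[C@@H](C(=C)C=O)[C@H](OC(=O)CC(C)C)C1 | intermediate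
43 | cis-fused 6,12-lactol with C14 aldehyde (not isolated; C12 unassigned) | O=C/C1=C/CC/C(CO[Si](c2ccccc2)(c2ccccc2)C(C)(C)C)=C\[C@H]2OC(O)C(=C)[C@H]2[C@H](OC(=O)CC(C)C)C1 | intermediate
44 | 15-O-TBDPS ether of the target | O=C/C1=C/CC/C(CO[Si](c2ccccc2)(c2ccccc2)C(C)(C)C)=C\[C@H]2OC(=O)C(=C)[C@H]2[C@H](OC(=O)CC(C)C)C1 | intermediate
45 | (1(10)E,4E,6R,7S,8R)-15-hydroxy-8-(3-methylbutanoyloxy)-14-oxogermacra-1(10),4,11(13)-trien-12,6-olide (CNP0345200.7) | C=C1C(=O)O[C@@H]2/C=C(/CO)CC/C=C(/C=O)C[C@@H](OC(=O)CC(C)C)[C@H]12 | target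

**Step count**
Total: 26 steps. Longest linear sequence: 22 steps (steps 1–4, 8–10 and 12–26).

**Steps most likely to fail, with fallbacks**

Step 20 (key step). The C10 carbanion may expel the C14 alkoxide (β-elimination to a vinyl sulfone), bromination may repeat under the heterogeneous conditions, or closure may go to the ring-trans episulfone. The fallback places the halogen before the base step. Setting out from sulfide 33, N-chlorosuccinimide (CH2Cl2, 0 °C) chlorinates an α-carbon through the chlorosulfonium ion to give the α-chloro sulfide F1 (drawn with chlorine on C1; the C10 isomer would converge). mCPBA/NaHCO3 (CH2Cl2, −20 → 0 °C) oxidises it at once to the α-chloro sulfone F2. KOt-Bu in THF at −78 °C then runs the classical Ramberg–Bäcklund reaction of an isolated α-halo sulfone, with no halogen source present in the base step, and rejoins the route at triene 37.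

Step 18. Intermolecular S-alkylation and disulfide formation may outrun closure of the eleven-membered ring, because the nucleophile is a secondary thiolate flanked by C9 and C14. The fallback exchanges the roles of the two termini. Setting out from chloro diol 28, KSAc with catalytic NaI in DMF (50 °C) gives the C1 thioacetate F3. MsCl/Et3N at −40 °C sulfonylates the less hindered C10 hydroxyl to give the C10 mesylate F4, and TESOTf/2,6-lutidine caps O8 to give the silyl ether F5. K2CO3 in degassed MeOH/DMF under high dilution then effects S-deacetylation and ring closure by the unhindered primary sulfur at C1 on the C10 mesylate with inversion, which rejoins the route at sulfide 33 with the same 10R configuration.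

Step 16. The alkoxyphosphonium-forming step may discriminate poorly between the C10 and C8 carbinols, or the 1,3-diol may dehydrate. The fallback tells the two hydroxyls apart by acylation before any C–S bond is made. Setting out from chloro diol 28, AcCl/2,4,6-collidine at −78 °C acetylates the less hindered C10 hydroxyl to give the 10-acetate F6 (a wrong isomer can be hydrolysed back to 28). TESOTf/2,6-lutidine gives the 8-O-TES ether F7, and K2CO3/MeOH at 0 °C removes the acetate to give the 10-ol F8. The Mitsunobu reaction with AcSH (PPh3, DIAD) on this single free hydroxyl rejoins the route at thioacetate 31.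

**Further compounds**
F1 | step 20 | α-chloro sulfide of 33 (chlorine on C1) | COc1ccc(COC[C@@H]2SC(Cl)CC/C(CO[Si](c3ccccc3)(c3ccccc3)C(C)(C)C)=C\[C@@H](O[Si](C)(C)C(C)(C)C)[C@@H](C(=C)COCc3ccc(OC)cc3)[C@H](O[Si](CC)(CC)CC)C2)cc1
F2 | step 20 | α-chloro sulfone (chlorine on C1) | COc1ccc(COC[C@@H]2S(=O)(=O)C(Cl)CC/C(CO[Si](c3ccccc3)(c3ccccc3)C(C)(C)C)=C\[C@@H](O[Si](C)(C)C(C)(C)C)[C@@H](C(=C)COCc3ccc(OC)cc3)[C@H](O[Si](CC)(CC)CC)C2)cc1
F3 | step 18 | C1 S-acetyl thioester of the 8,10-diol | C=C(COCc1ccc(OC)cc1)[C@@H]([C@H](O)C[C@H](O)COCc1ccc(OC)cc1)[C@H](O[Si](C)(C)C(C)(C)C)/C=C(\CCCSC(C)=O)CO[Si](c1ccccc1)(c1ccccc1)C(C)(C)C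
F4 | step 18 | C10 mesylate of F3 | C=C(COCc1ccc(OC)cc1)[C@@H]([C@H](O)C[C@H](OS(C)(=O)=O)COCc1ccc(OC)cc1)[C@H](O[Si](C)(C)C(C)(C)C)/C=C(\CCCSC(C)=O)CO[Si](c1ccccc1)(c1ccccc1)C(C)(C)C
F5 | step 18 | 8-O-TES ether of F4 | C=C(COCc1ccc(OC)cc1)[C@@H]([C@H](O[Si](CC)(CC)CC)C[C@H](OS(C)(=O)=O)COCc1ccc(OC)cc1)[C@H](O[Si](C)(C)C(C)(C)C)/C=C(\CCCSC(C)=O)CO[Si](c1ccccc1)(c1ccccc1)C(C)(C)C
F6 | step 16 | 10-acetate of 28 | C=C(COCc1ccc(OC)cc1)[C@@H]([C@H](O)C[C@H](OC(C)=O)COCc1ccc(OC)cc1)[C@H](O[Si](C)(C)C(C)(C)C)/C=C(\CCCCl)CO[Si](c1ccccc1)(c1ccccc1)C(C)(C)C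
F7 | step 16 | 8-O-TES ether of F6 | C=C(COCc1ccc(OC)cc1)[C@@H]([C@H](O[Si](CC)(CC)CC)C[C@H](OC(C)=O)COCc1ccc(OC)cc1)[C@H](O[Si](C)(C)C(C)(C)C)/C=C(\CCCCl)CO[Si](c1ccccc1)(c1ccccc1)C(C)(C)C
F8 | step 16 | 10-ol with 8-O-TES (10S) | C=C(COCc1ccc(OC)cc1)[C@@H]([C@H](O[Si](CC)(CC)CC)C[C@H](O)COCc1ccc(OC)cc1)[C@H](O[Si](C)(C)C(C)(C)C)/C=C(\CCCCl)CO[Si](c1ccccc1)(c1ccccc1)C(C)(C)C
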